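**Retrosynthetic overview**
1. Ester C7–O bond: the target comes from (7S)-7-hydroxy-azaphilone 21 and the silyl-protected (2R,3R,4S)-acid 31. The cyclohexenone C=O is carried as a silylated allylic alcohol and unveiled last by MnO2.
2. Pyran ring and dearomatised ring: both arise in one operation from keto-aldehyde 19 by a flavin-dependent monooxygenase (hydroxylative dearomatisation, then spontaneous cyclodehydration), which sets C7.
3. Keto-aldehyde 19: Sonogashira coupling of bromo-resorcinaldehyde 15 with alkyne 10, then gold-catalysed carbonyl-assisted alkyne hydration.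
4. Cyclohexene 10: catalytic asymmetric Diels–Alder reaction of an achiral crotonyl imide with 1-acetoxybutadiene, which sets the first stereocentres.
5. Acid 31: from tiglic acid by two asymmetric hydrogenations and a Fráter–Seebach methylation. Ring order: cyclohexene (Diels–Alder), benzene ring bought, then pyran ring plus dearomatised ring in the enzymatic step.

Assumption: compounds 1, 2, 4, 11, 22 and 24 are bought, the S-selective monooxygenase is of the AfoD type (the AzaH type gives the 7R series) and is used as E. coli lysate; TBS = tert-butyldimethylsilyl.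

**Route**

Step 1
Reactants: 1 oxazolidin-2-one; 2 (E)-but-2-enoyl chloride
Product: 3 3-[(E)-but-2-enoyl]oxazolidin-2-one
Conditions: n-BuLi, THF, −78 °C; then 2, −78 → 0 °C
Reagents that add atoms: none
Why: N-acylation of the lithiated carbamate by the acid chloride (nucleophilic acyl substitution) gives a two-point-binding dienophile; no stereocentre is formed.

Step 2
Reactants: 3 3-[(E)-but-2-enoyl]oxazolidin-2-one; 4 (E)-buta-1,3-dien-1-yl acetate
Product: 5 3-[(1S,2R,6R)-2-acetoxy-6-methylcyclohex-3-ene-1-carbonyl]oxazolidin-2-one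
Conditions: [Cu((S,S)-t-Bu-box)](SbF6)2 (10 mol%), CH2Cl2, rt, 48 h, 3 equiv of 4
Reagents that add atoms: none
Why: Evans bis(oxazoline)–divalent copper catalysed Diels–Alder reaction, in which the chelated s-cis imide is attacked endo on its α-Re face with "ortho" regiochemistry, so C1 (S) and C2 (R) are set by the catalyst and the C6 methyl (R) ends trans to the acyl group because the dienophile is E.

Step 3
Reactants: 5 3-[(1S,2R,6R)-2-acetoxy-6-methylcyclohex-3-ene-1-carbonyl]oxazolidin-2-one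
Product: 6 (1R,5R,6R)-6-(hydroxymethyl)-5-methylcyclohex-2-en-1-ol
Conditions: LiAlH4, THF, 0 °C; then H2O
Reagents that add atoms: none
Why: Hydride reduction cleaves the imide to the primary alcohol and removes the acetate without touching any stereocentre.

Step 4
Reactants: 6 (1R,5R,6R)-6-(hydroxymethyl)-5-methylcyclohex-2-en-1-ol
Product: 7 tert-butyl{[(1R,2R,6R)-2-(TBSO)-6-methylcyclohex-3-en-1-yl]methoxy}dimethylsilane
Conditions: TBSOTf (2.5 equiv), 2,6-lutidine, CH2Cl2, −78 → 0 °C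
Reagents that add atoms: tert-butyldimethylsilyl triflate, CC(C)(C)[Si](C)(C)OS(=O)(=O)C(F)(F)F
Why: Silyl triflate silylation protects both hydroxyls, including the hindered allylic one.

Step 5
Reactants: 7 tert-butyl{[(1R,2R,6R)-2-(TBSO)-6-methylcyclohex-3-en-1-yl]methoxy}dimethylsilane
Product: 8 [(1R,2R,6R)-2-(TBSO)-6-methylcyclohex-3-en-1-yl]methanol
Conditions: HF·pyridine, pyridine, THF, 0 °C
Reagents that add atoms: none
Why: Buffered fluoride desilylation removes the unhindered primary silyl ether much faster than the hindered secondary allylic one (selective deprotection).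

Step 6
Reactants: 8 [(1R,2R,6R)-2-(TBSO)-6-methylcyclohex-3-en-1-yl]methanol
Product: 9 (1S,2R,6R)-2-(TBSO)-6-methylcyclohex-3-ene-1-carbaldehyde
Conditions: Dess–Martin periodinane, CH2Cl2, 0 °C → rt
Reagents that add atoms: none
Why: Dess–Martin oxidation is base-free, so the α-stereocentre is not epimerised and the β-silyloxy group is not eliminated.

Step 7
Reactants: 9 (1S,2R,6R)-2-(TBSO)-6-methylcyclohex-3-ene-1-carbaldehyde
Product: 10 tert-butyl{[(1R,5R,6R)-6-ethynyl-5-methylcyclohex-2-en-1-yl]oxy}dimethylsilane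
Conditions: dimethyl (1-diazo-2-oxopropyl)phosphonate, K2CO3, MeOH, 0 °C → rt
Reagents that add atoms: dimethyl (1-diazo-2-oxopropyl)phosphonate, COP(=O)(OC)C(=[N+]=[N-])C(C)=O
Why: Ohira–Bestmann (Seyferth–Gilbert) homologation turns the aldehyde into the terminal alkyne under mild carbonate conditions that keep the α-centre.

Step 8
Reactants: 11 1-bromo-3,5-dimethoxybenzene
Product: 12 5-bromo-1,3-dimethoxy-2-methylbenzene
Conditions: LiN(i-Pr)2, THF, −78 °C; MeI, −78 °C → rt
Reagents that add atoms: iodomethane, CI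
Why: Directed ortho-metalation at the position flanked by both methoxy groups (an amide base avoids Br–Li exchange), then methylation.

Step 9
Reactants: 12 5-bromo-1,3-dimethoxy-2-methylbenzene
Product: 14 6-bromo-2,4-dimethoxy-3-methylbenzaldehyde, via aryl iminium dichlorophosphate 13 (not isolated)
Conditions: POCl3, DMF, 0 → 80 °C; then H2O
Reagents that add atoms: N,N-dimethylformamide, CN(C)C=O; water, O
Why: Vilsmeier–Haack formylation at the only free ring position, which is ortho/para to the two methoxy groups.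

Step 10
Reactants: 14 6-bromo-2,4-dimethoxy-3-methylbenzaldehyde
Product: 15 6-bromo-2,4-dihydroxy-3-methylbenzaldehyde
Conditions: BBr3, CH2Cl2, −78 °C → rt; then H2O
Reagents that add atoms: none
Why: Lewis-acid ether cleavage frees both phenols before any acid-sensitive group is present.

Step 11
Reactants: 15 6-bromo-2,4-dihydroxy-3-methylbenzaldehyde; 10 tert-butyl{[(1R,5R,6R)-6-ethynyl-5-methylcyclohex-2-en-1-yl]oxy}dimethylsilane
Product: 16 6-{[(1R,2R,6R)-2-(TBSO)-6-methylcyclohex-3-en-1-yl]ethynyl}-2,4-dihydroxy-3-methylbenzaldehyde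
Conditions: Pd(PPh3)2Cl2 (5 mol%), CuI (10 mol%), Et3N, DMF, 60 °C
Reagents that add atoms: none
Why: Sonogashira coupling of the formyl-activated aryl bromide tolerates the free phenols, and no phenol sits ortho to the alkyne, so no benzofuran can form.

Step 12
Reactants: 16 6-{[(1R,2R,6R)-2-(TBSO)-6-methylcyclohex-3-en-1-yl]ethynyl}-2,4-dihydroxy-3-methylbenzaldehyde
Product: 19 2,4-dihydroxy-3-methyl-6-{2-oxo-2-[(1S,2R,6R)-2-(TBSO)-6-methylcyclohex-3-en-1-yl]ethyl}benzaldehyde, via benzopyrylium trifluoroacetate 17 (not isolated), via lactol 18 (not isolated)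
Conditions: Au(OAc)3 (5 mol%), CF3CO2H, ClCH2CH2Cl, rt, 10 min; then H2O/MeCN, rt
Reagents that add atoms: water, O
Why: Carbonyl-assisted 6-endo-dig cycloisomerisation under trivalent gold catalysis gives the 2-benzopyrylium salt, which adds water at C1 and opens by ring–chain tautomerism, placing the ketone on the carbon next to the cyclohexene (regioselective formal alkyne hydration) without creating a stereocentre.

Step 13
Reactants: 19 2,4-dihydroxy-3-methyl-6-{2-oxo-2-[(1S,2R,6R)-2-(TBSO)-6-methylcyclohex-3-en-1-yl]ethyl}benzaldehyde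
Product: 21 (7S)-7-hydroxy-7-methyl-3-[(1S,2R,6R)-2-(TBSO)-6-methylcyclohex-3-en-1-yl]-6H-isochromene-6,8(7H)-dione, via dearomatised o-quinol 20 (not isolated)
Conditions: flavin-dependent monooxygenase (S-selective, AfoD type, E. coli lysate), NADP+ (cat.), phosphite dehydrogenase, Na2HPO3, air, K2HPO4/KH2PO4 buffer pH 8.0, 10% DMSO, 30 °C
Reagents that add atoms: dioxygen, O=O
Why: Enzymatic hydroxylative dearomatisation, in which the flavin hydroperoxide delivers OH to one face of the methyl-bearing resorcinol carbon and so sets C7 (S), followed by spontaneous cyclodehydration of the enolised ketone onto the aldehyde to close the pyran.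

Step 14
Reactants: 22 (E)-2-methylbut-2-enoic acid
Product: 23 (S)-2-methylbutanoic acid
Conditions: Ru(OAc)2[(S)-H8-BINAP] (0.5 mol%), H2 (1.5 atm), MeOH, 15 °C
Reagents that add atoms: none
Why: Carboxylate-directed asymmetric hydrogenation (Noyori–Takaya) on divalent ruthenium delivers hydrogen to one alkene face and sets side-chain C4 as S.

Step 15
Reactants: 23 (S)-2-methylbutanoic acid; 24 potassium 3-methoxy-3-oxopropanoate
Product: 26 methyl (4S)-4-methyl-3-oxohexanoate, via acyl imidazolide 25 (not isolated)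
Conditions: 1,1'-carbonyldiimidazole, THF, rt; then 24, MgCl2, THF, rt → 45 °C; then HCl (aq)
Reagents that add atoms: none
Why: Masamune–Brooks decarboxylative Claisen condensation acylates the magnesium malonate half-ester under near-neutral conditions, so the α-stereocentre is kept.

Step 16
Reactants: 26 methyl (4S)-4-methyl-3-oxohexanoate
Product: 27 methyl (3S,4S)-3-hydroxy-4-methylhexanoate
Conditions: RuCl2[(R)-BINAP] (0.5 mol%), H2 (50 atm), MeOH, 50 °C
Reagents that add atoms: none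
Why: Noyori asymmetric hydrogenation of the ester-chelated ketone is catalyst-controlled and gives the 3S alcohol (same spatial sense as (R)-3-hydroxybutanoate; the descriptor differs only because sec-butyl outranks CH2CO2Me), while C4 is untouched.

Step 17
Reactants: 27 methyl (3S,4S)-3-hydroxy-4-methylhexanoate
Product: 28 methyl (2R,3R,4S)-3-hydroxy-2,4-dimethylhexanoate
Conditions: LiN(i-Pr)2 (2.2 equiv), THF, −78 → −20 °C; MeI, −78 → 0 °C; then H2O
Reagents that add atoms: iodomethane, CI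
Why: Fráter–Seebach alkylation, in which the chelated alkoxide–enolate dianion is methylated on the face away from the C3 substituent, giving the 2,3-anti (2R) product.

Step 18
Reactants: 28 methyl (2R,3R,4S)-3-hydroxy-2,4-dimethylhexanoate
Product: 29 (2R,3R,4S)-3-hydroxy-2,4-dimethylhexanoic acid
Conditions: LiOH, THF/H2O, 0 °C → rt; then HCl (aq)
Reagents that add atoms: lithium hydroxide, [Li+].[OH-]
Why: Saponification of the unprotected β-hydroxy ester proceeds through the carboxylate without epimerising C2.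

Step 19
Reactants: 29 (2R,3R,4S)-3-hydroxy-2,4-dimethylhexanoic acid
Product: 31 (2R,3R,4S)-3-(TBSO)-2,4-dimethylhexanoic acid, via silyl ester 30 (not isolated)
Conditions: TBSOTf (2.5 equiv), 2,6-lutidine, CH2Cl2, 0 °C; then AcOH/THF/H2O, rt
Reagents that add atoms: tert-butyldimethylsilyl triflate, CC(C)(C)[Si](C)(C)OS(=O)(=O)C(F)(F)F
Why: Bis-silylation followed by mild hydrolysis of the labile silyl ester leaves only the hindered secondary silyl ether (protection).

Step 20
Reactants: 31 (2R,3R,4S)-3-(TBSO)-2,4-dimethylhexanoic acid; 21 (7S)-7-hydroxy-7-methyl-3-[(1S,2R,6R)-2-(TBSO)-6-methylcyclohex-3-en-1-yl]-6H-isochromene-6,8(7H)-dione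
Product: 33 (7S)-7-methyl-6,8-dioxo-3-[(1S,2R,6R)-2-(TBSO)-6-methylcyclohex-3-en-1-yl]-7,8-dihydro-6H-isochromen-7-yl (2R,3R,4S)-3-(TBSO)-2,4-dimethylhexanoate, via acid chloride 32 (not isolated)
Conditions: 1-chloro-N,N,2-trimethylprop-1-en-1-amine, CH2Cl2, 0 °C → rt; then 21, DMAP (3 equiv), CH2Cl2, 0 °C → rt
Reagents that add atoms: none
Why: Neutral acid chloride formation (Ghosez reagent) and DMAP-mediated acylation of the acidic tertiary C7 hydroxyl, the only free OH in 21, with no triethylamine present to limit ketene-type epimerisation of C2.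

Step 21
Reactants: 33 (7S)-7-methyl-6,8-dioxo-3-[(1S,2R,6R)-2-(TBSO)-6-methylcyclohex-3-en-1-yl]-7,8-dihydro-6H-isochromen-7-yl (2R,3R,4S)-3-(TBSO)-2,4-dimethylhexanoate
Product: 34 (7S)-3-[(1S,2R,6R)-2-hydroxy-6-methylcyclohex-3-en-1-yl]-7-methyl-6,8-dioxo-7,8-dihydro-6H-isochromen-7-yl (2R,3R,4S)-3-hydroxy-2,4-dimethylhexanoate
Conditions: HF·pyridine, pyridine, THF, 0 °C → rt
Reagents that add atoms: none
Why: Global fluoride desilylation under mildly acidic, non-basic conditions that the azaphilone and the tertiary ester tolerate.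

Step 22
Reactants: 34 (7S)-3-[(1S,2R,6R)-2-hydroxy-6-methylcyclohex-3-en-1-yl]-7-methyl-6,8-dioxo-7,8-dihydro-6H-isochromen-7-yl (2R,3R,4S)-3-hydroxy-2,4-dimethylhexanoate
Product: 35 muyocopronone A, (7S)-7-methyl-3-[(1R,6R)-6-methyl-2-oxocyclohex-3-en-1-yl]-6,8-dioxo-7,8-dihydro-6H-isochromen-7-yl (2R,3R,4S)-3-hydroxy-2,4-dimethylhexanoate
Conditions: MnO2 (activated, 20 equiv), CH2Cl2, rt
Reagents that add atoms: none
Why: Chemoselective allylic oxidation by MnO2 gives the enone and leaves the saturated side-chain carbinol, while the ring centre next to the new ketone stays trans to the methyl, which is also its thermodynamic arrangement.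

**Compound list**
1 | oxazolidin-2-one | O=C1NCCO1 | starting material
2 | (E)-but-2-enoyl chloride | C/C=C/C(=O)Cl | starting material
3 | 3-[(E)-but-2-enoyl]oxazolidin-2-one | C/C=C/C(=O)N1CCOC1=O | intermediate
4 | (E)-buta-1,3-dien-1-yl acetate | CC(=O)O/C=C/C=C | starting material
5 | 3-[(1S,2R,6R)-2-acetoxy-6-methylcyclohex-3-ene-1-carbonyl]oxazolidin-2-one | O=C(N1CCOC1=O)[C@@H]2[C@H](OC(C)=O)C=CC[C@H]2C | intermediate
6 | (1R,5R,6R)-6-(hydroxymethyl)-5-methylcyclohex-2-en-1-ol | OC[C@@H]1[C@H](O)C=CC[C@H]1C | intermediate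
7 | tert-butyl{[(1R,2R,6R)-2-[(tert-butyldimethylsilyl)oxy]-6-methylcyclohex-3-en-1-yl]methoxy}dimethylsilane | CC(C)(C)[Si](C)(C)OC[C@@H]1[C@H](O[Si](C)(C)C(C)(C)C)C=CC[C@H]1C | intermediate
8 | [(1R,2R,6R)-2-[(tert-butyldimethylsilyl)oxy]-6-methylcyclohex-3-en-1-yl]methanol | OC[C@@H]1[C@H](O[Si](C)(C)C(C)(C)C)C=CC[C@H]1C | intermediate
9 | (1S,2R,6R)-2-[(tert-butyldimethylsilyl)oxy]-6-methylcyclohex-3-ene-1-carbaldehyde | O=C[C@@H]1[C@H](O[Si](C)(C)C(C)(C)C)C=CC[C@H]1C | intermediate
10 | tert-butyl{[(1R,5R,6R)-6-ethynyl-5-methylcyclohex-2-en-1-yl]oxy}dimethylsilane | C#C[C@@H]1[C@H](O[Si](C)(C)C(C)(C)C)C=CC[C@H]1C | intermediate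
11 | 1-bromo-3,5-dimethoxybenzene | COc1cc(Br)cc(OC)c1 | starting material
12 | 5-bromo-1,3-dimethoxy-2-methylbenzene | COc1cc(Br)cc(OC)c1C | intermediate
13 | N-[(6-bromo-2,4-dimethoxy-3-methylphenyl)methylidene]-N-methylmethanaminium dichlorophosphate | COc1cc(Br)c(C=[N+](C)C)c(OC)c1C.[O-]P(=O)(Cl)Cl | intermediate (not isolated)
14 | 6-bromo-2,4-dimethoxy-3-methylbenzaldehyde | COc1cc(Br)c(C=O)c(OC)c1C | intermediate
15 | 6-bromo-2,4-dihydroxy-3-methylbenzaldehyde | Cc1c(O)cc(Br)c(C=O)c1O | intermediate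
16 | 6-{[(1R,2R,6R)-2-[(tert-butyldimethylsilyl)oxy]-6-methylcyclohex-3-en-1-yl]ethynyl}-2,4-dihydroxy-3-methylbenzaldehyde | Cc1c(O)cc(C#C[C@@H]2[C@H](O[Si](C)(C)C(C)(C)C)C=CC[C@H]2C)c(C=O)c1O | intermediate
17 | 6,8-dihydroxy-7-methyl-3-[(1S,2R,6R)-2-[(tert-butyldimethylsilyl)oxy]-6-methylcyclohex-3-en-1-yl]isochromenylium trifluoroacetate | Cc1c(O)cc2cc([C@@H]3[C@H](O[Si](C)(C)C(C)(C)C)C=CC[C@H]3C)[o+]cc2c1O.[O-]C(=O)C(F)(F)F | intermediate (not isolated)
18 | 7-methyl-3-[(1S,2R,6R)-2-[(tert-butyldimethylsilyl)oxy]-6-methylcyclohex-3-en-1-yl]-1H-isochromene-1,6,8-triol (both C1 epimers) | Cc1c(O)cc2C=C([C@@H]3[C@H](O[Si](C)(C)C(C)(C)C)C=CC[C@H]3C)OC(O)c2c1O | intermediate (not isolated)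
19 | 2,4-dihydroxy-3-methyl-6-{2-oxo-2-[(1S,2R,6R)-2-[(tert-butyldimethylsilyl)oxy]-6-methylcyclohex-3-en-1-yl]ethyl}benzaldehyde | Cc1c(O)cc(CC(=O)[C@@H]2[C@H](O[Si](C)(C)C(C)(C)C)C=CC[C@H]2C)c(C=O)c1O | intermediate
20 | (5S)-4,5-dihydroxy-5-methyl-6-oxo-2-{2-oxo-2-[(1S,2R,6R)-2-[(tert-butyldimethylsilyl)oxy]-6-methylcyclohex-3-en-1-yl]ethyl}cyclohexa-1,3-diene-1-carbaldehyde | O[C@@]1(C)C(O)=CC(CC(=O)[C@@H]2[C@H](O[Si](C)(C)C(C)(C)C)C=CC[C@H]2C)=C(C=O)C1=O | intermediate (not isolated)
21 | (7S)-7-hydroxy-7-methyl-3-[(1S,2R,6R)-2-[(tert-butyldimethylsilyl)oxy]-6-methylcyclohex-3-en-1-yl]-6H-isochromene-6,8(7H)-dione | O[C@@]1(C)C(=O)C=C2C=C([C@@H]3[C@H](O[Si](C)(C)C(C)(C)C)C=CC[C@H]3C)OC=C2C1=O | intermediate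
22 | (E)-2-methylbut-2-enoic acid (tiglic acid) | C/C=C(\C)C(=O)O | starting material
23 | (S)-2-methylbutanoic acid | CC[C@H](C)C(=O)O | intermediate
24 | potassium 3-methoxy-3-oxopropanoate | COC(=O)CC(=O)[O-].[K+] | starting material
25 | (2S)-1-(1H-imidazol-1-yl)-2-methylbutan-1-one | CC[C@H](C)C(=O)n1ccnc1 | intermediate (not isolated)
26 | methyl (4S)-4-methyl-3-oxohexanoate | CC[C@H](C)C(=O)CC(=O)OC | intermediate
27 | methyl (3S,4S)-3-hydroxy-4-methylhexanoate | CC[C@H](C)[C@@H](O)CC(=O)OC | intermediate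
28 | methyl (2R,3R,4S)-3-hydroxy-2,4-dimethylhexanoate | CC[C@H](C)[C@@H](O)[C@@H](C)C(=O)OC | intermediate
29 | (2R,3R,4S)-3-hydroxy-2,4-dimethylhexanoic acid | CC[C@H](C)[C@@H](O)[C@@H](C)C(=O)O | intermediate
30 | tert-butyldimethylsilyl (2R,3R,4S)-3-[(tert-butyldimethylsilyl)oxy]-2,4-dimethylhexanoate | CC[C@H](C)[C@@H](O[Si](C)(C)C(C)(C)C)[C@@H](C)C(=O)O[Si](C)(C)C(C)(C)C | intermediate (not isolated)
31 | (2R,3R,4S)-3-[(tert-butyldimethylsilyl)oxy]-2,4-dimethylhexanoic acid | CC[C@H](C)[C@@H](O[Si](C)(C)C(C)(C)C)[C@@H](C)C(=O)O | intermediate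
32 | (2R,3R,4S)-3-[(tert-butyldimethylsilyl)oxy]-2,4-dimethylhexanoyl chloride | CC[C@H](C)[C@@H](O[Si](C)(C)C(C)(C)C)[C@@H](C)C(Cl)=O | intermediate (not isolated)
33 | (7S)-7-methyl-6,8-dioxo-3-[(1S,2R,6R)-2-[(tert-butyldimethylsilyl)oxy]-6-methylcyclohex-3-en-1-yl]-7,8-dihydro-6H-isochromen-7-yl (2R,3R,4S)-3-[(tert-butyldimethylsilyl)oxy]-2,4-dimethylhexanoate | CC[C@H](C)[C@@H](O[Si](C)(C)C(C)(C)C)[C@@H](C)C(=O)O[C@@]1(C)C(=O)C=C2C=C([C@@H]3[C@H](O[Si](C)(C)C(C)(C)C)C=CC[C@H]3C)OC=C2C1=O | intermediate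
34 | (7S)-3-[(1S,2R,6R)-2-hydroxy-6-methylcyclohex-3-en-1-yl]-7-methyl-6,8-dioxo-7,8-dihydro-6H-isochromen-7-yl (2R,3R,4S)-3-hydroxy-2,4-dimethylhexanoate | CC[C@H](C)[C@@H](O)[C@@H](C)C(=O)O[C@@]1(C)C(=O)C=C2C=C([C@@H]3[C@H](O)C=CC[C@H]3C)OC=C2C1=O | intermediate
35 | muyocopronone A | CC[C@H](C)[C@@H](O)[C@@H](C)C(=O)O[C@@]1(C)C(=O)C=C2C=C([C@@H]3C(=O)C=CC[C@H]3C)OC=C2C1=O | target

**Totals and weak points**
Total step count: 22.
Longest linear sequence: 13 steps (steps 1–7, 11–13, 20–22).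

Step 2 is the least precedented pairing in the route: a β-methyl dienophile with a moderately reactive 1-acyloxy diene may react slowly or with eroded endo and enantioselectivity. The fallback sets out from 4 and switches from Lewis-acid chelate catalysis to iminium organocatalysis. (E)-But-2-enal (C/C=C/C=O) and 4 react under (5R)-5-benzyl-2,2,3-trimethylimidazolidin-4-one hydrochloride (20 mol%) in MeCN/H2O to give (1R,5R,6S)-6-formyl-5-methylcyclohex-2-en-1-yl acetate F1. LiAlH4 in THF reduces F1 to diol 6, where the route is rejoined.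

Step 13 may fail because the bulky, lipophilic silyl-bearing side chain may not fit the enzyme, or may give poor conversion or facial selectivity. The fallback sets out from 19 and replaces biocatalysis by a chemical oxidative dearomatisation. CF3CO2H in ClCH2CH2Cl returns 19 to pyrylium 17, and IBX with catalytic Bu4NI hydroxylates C7 without facial control. This gives 21 together with its C7 epimer (7R)-7-hydroxy-7-methyl-3-[(1S,2R,6R)-2-[(tert-butyldimethylsilyl)oxy]-6-methylcyclohex-3-en-1-yl]-6H-isochromene-6,8(7H)-dione F2. Because the cyclohexene is already enantiopure the two are diastereomers and are separated by chromatography; the route is rejoined at 21.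

Step 20 joins a tertiary alcohol to an α-branched, β-silyloxy acid, so acylation may be slow and C2 of the acyl group may epimerise. The fallback sets out from 31 and 19 and installs the acyloxy group during the dearomatisation instead of esterifying afterwards. Ligand exchange of PhI(OAc)2 with 31 (chlorobenzene, 50 °C, reduced pressure) gives phenyl-λ3-iodanediyl bis[(2R,3R,4S)-3-[(tert-butyldimethylsilyl)oxy]-2,4-dimethylhexanoate] F3. Keto-aldehyde 19 is converted to pyrylium 17 with CF3CO2H and oxidised by F3 in a Wessely-type acyloxylation with trivalent iodine. This gives 33 and its C7 epimer (7R)-7-methyl-6,8-dioxo-3-[(1S,2R,6R)-2-[(tert-butyldimethylsilyl)oxy]-6-methylcyclohex-3-en-1-yl]-7,8-dihydro-6H-isochromen-7-yl (2R,3R,4S)-3-[(tert-butyldimethylsilyl)oxy]-2,4-dimethylhexanoate F4, which are separated by chromatography; the route is rejoined at 33.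

**Further compounds**
F1 | step 2 | (1R,5R,6S)-6-formyl-5-methylcyclohex-2-en-1-yl acetate | O=C[C@@H]1[C@H](OC(C)=O)C=CC[C@H]1C
F2 | step 13 | (7R)-7-hydroxy-7-methyl-3-[(1S,2R,6R)-2-[(tert-butyldimethylsilyl)oxy]-6-methylcyclohex-3-en-1-yl]-6H-isochromene-6,8(7H)-dione | O[C@]1(C)C(=O)C=C2C=C([C@@H]3[C@H](O[Si](C)(C)C(C)(C)C)C=CC[C@H]3C)OC=C2C1=O
F3 | step 20 | phenyl-λ3-iodanediyl bis[(2R,3R,4S)-3-[(tert-butyldimethylsilyl)oxy]-2,4-dimethylhexanoate] | CC[C@H](C)[C@@H](O[Si](C)(C)C(C)(C)C)[C@@H](C)C(=O)OI(OC(=O)[C@H](C)[C@H](O[Si](C)(C)C(C)(C)C)[C@@H](C)CC)c1ccccc1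
F4 | step 20 | (7R)-7-methyl-6,8-dioxo-3-[(1S,2R,6R)-2-[(tert-butyldimethylsilyl)oxy]-6-methylcyclohex-3-en-1-yl]-7,8-dihydro-6H-isochromen-7-yl (2R,3R,4S)-3-[(tert-butyldimethylsilyl)oxy]-2,4-dimethylhexanoate | CC[C@H](C)[C@@H](O[Si](C)(C)C(C)(C)C)[C@@H](C)C(=O)O[C@]1(C)C(=O)C=C2C=C([C@@H]3[C@H](O[Si](C)(C)C(C)(C)C)C=CC[C@H]3C)OC=C2C1=O
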